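**Retrosynthetic overview**
1. Target 21 ⇐ fluoride desilylation of 20 ⇐ Mitsunobu inversion at C3 of β-carbinol 16 with (Z)-4-acetoxy-2-methylbut-2-enoic acid 19 (from 3-methylfuran-2(5H)-one).
2. 16 ⇐ α-face hydride reduction of ketone 15 ⇐ C4–C(sp2) bond by palladium coupling of silyl enol ether 11 with a 2-bromoacrylate (new reaction).
3. 11 ⇐ double methylenation of keto-acetal 7: the pyranone C=O becomes the CH2=C(CH2OH) unit and the anomeric carbon becomes the vinyl group, so the two groups are cis by ring constraint.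
4. 7 ⇐ Diels–Alder annulation of bis-silyloxydiene 6 onto pyranone 3 (sets C1, C5, C6).
5. 3 ⇐ key step: Achmatowicz ring expansion of furan 1, then enantioselective acetylation. Ring order: pyranone (by ring expansion), then the cyclohexane (the only ring of the target), after which the pyran is opened.

Assumption: (4-methylfuran-2-yl)methanol (1) and sodium formylacetone (4) are taken as purchasable catalogue compounds.
Naming convention: ring carbons keep the target numbering (C1 quaternary, C2 CH2, C3 and C5 oxygen-bearing, C4 and C6 side-chain-bearing); β is the face of the C1 methyl group, α the opposite face.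

**Step 1**
Reactants: 1 (4-methylfuran-2-yl)methanol
Product: 2 (±)-6-hydroxy-5-methyl-2H-pyran-3(6H)-one
Conditions: NBS (1.05 equiv), NaHCO3, NaOAc, THF/H2O 4:1, 0 °C
Reagents that add atoms: water, O
Why: Achmatowicz rearrangement, the key ring expansion: NBS/water oxidises the furan to a cis-enedione whose hydroxymethyl group closes on the aldehyde, so the five-membered furan becomes the six-membered pyranone that holds the enone for the annulation, the ketone and O–CH2 unit of the later CH2=C–CH2OH side chain and the masked aldehyde of the later vinyl group, while the new hemiacetal centre stays configurationally mobile.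

**Step 2**
Reactants: 2 (±)-6-hydroxy-5-methyl-2H-pyran-3(6H)-one
Product: 3 (2S)-3-methyl-5-oxo-5,6-dihydro-2H-pyran-2-yl acetate
Conditions: Ac2O (1.3 equiv), (S)-benzotetramisole [(S)-2-phenyl-2,3-dihydroimidazo[2,1-b][1,3]benzothiazole, C15H12N2S] (5 mol %), 2,6-lutidine, CHCl3, 0 °C
Reagents that add atoms: acetic anhydride, CC(=O)OC(C)=O
Why: Dynamic kinetic resolution by enantioselective acyl transfer (chiral isothiourea catalysis): the lactol enantiomers interconvert through the open form while the catalyst acetylates one of them, which fixes the S centre that later shields one face of the enone, the sense being predicted from published acylations of related lactols and checked on a pilot run (the antipodal catalyst is used if it is the reverse).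

**Step 3**
Reactants: 4 sodium 3-oxobut-1-en-1-olate (sodium formylacetone)
Product: 6 (E)-1,3-bis(tert-butyldimethylsilyloxy)buta-1,3-diene, via silyloxy enone 5 (not isolated)
Conditions: TBSOTf (2.1 equiv), Et3N (1.3 equiv), Et2O, 0 °C → rt
Reagents that add atoms: tert-butyldimethylsilyl triflate, CC(C)(C)[Si](C)(C)OS(=O)(=O)C(F)(F)F
Why: Silyl enol ether formation: the enolate oxygen is silylated first and R3SiOTf/Et3N then enolises the methyl ketone of 5 to give the electron-rich E diene.

**Step 4**
Reactants: 3 (2S)-3-methyl-5-oxo-5,6-dihydro-2H-pyran-2-yl acetate; 6 (E)-1,3-bis(tert-butyldimethylsilyloxy)buta-1,3-diene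
Product: 7 cis-fused (1S)-1-acetoxy-8a-methyl-5,7-bis(tert-butyldimethylsilyloxy)-4a,5,8,8a-tetrahydro-1H-isochromen-4(3H)-one (target numbering: C1 β-methyl; C1–acetal and C6–ketone bonds α; C5 α-OTBS; OAc cis to methyl)
Conditions: 6 (1.5 equiv), toluene, BHT (trace), 80 °C, 36 h
Reagents that add atoms: none
Why: Diels–Alder reaction: the CH2 terminus of the diene bonds to the β-carbon of the enone (future C1) and the silyloxy-bearing terminus to the α-carbon (future C6) on the face anti to the acetoxy group, which sets C1 and C6 as a cis ring fusion (so the two later alkenyl groups are cis) and, through the endo transition state, places the C5 silyloxy group on the same α face.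

**Step 5**
Reactants: 7 cis-fused keto-acetal adduct
Product: 11 1β-methyl-1α-vinyl-3,5α-bis(tert-butyldimethylsilyloxy)-6α-[3-(triethylsilyloxy)prop-1-en-2-yl]cyclohex-3-ene, via methylene acetal 8 (not isolated), via hydroxy aldehyde 9 (not isolated), via allylic alcohol 10 (not isolated)
Conditions: Ph3PCH3Br (3.5 equiv), KN(SiMe3)2 (3.3 equiv), THF, −78 → 25 °C; KOtBu (1.3 equiv), 0 °C → rt; Et3SiCl (4 equiv), 0 °C
Reagents that add atoms: methyltriphenylphosphonium bromide, C[P+](c1ccccc1)(c1ccccc1)c1ccccc1.[Br-]; chlorotriethylsilane, CC[Si](Cl)(CC)CC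
Why: Two Wittig methylenations and an O-silylation in one flask: the ylide converts the ring ketone into the exocyclic methylene while C6 is still locked in the cis-fused ring, tert-butoxide then transesterifies the anomeric acetate so that the lactolate opens to the alkoxy aldehyde, which is methylenated to the vinyl group at the non-epimerisable quaternary C1, and the primary alkoxide is trapped as its triethylsilyl ether.

**Step 6**
Reactants: 12 2,3-dibromopropanoyl chloride
Product: 14 2-(trimethylsilyl)ethyl 2-bromoprop-2-enoate, via dibromo ester 13 (not isolated)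
Conditions: Me3SiCH2CH2OH (1.0 equiv), Et3N (2.2 equiv), CH2Cl2, −20 → 0 °C
Reagents that add atoms: 2-(trimethylsilyl)ethanol, C[Si](C)(C)CCO
Why: Esterification of the acid chloride followed by E2 loss of HBr (α-proton and β-bromide) from the 2,3-dibromo ester gives the 2-bromoacrylate.

**Step 7**
Reactants: 11 silyl enol ether; 14 2-(trimethylsilyl)ethyl 2-bromoprop-2-enoate
Product: 15 2-(trimethylsilyl)ethyl 2-[1β-methyl-3-oxo-1α-vinyl-5α-(tert-butyldimethylsilyloxy)-6α-[3-(triethylsilyloxy)prop-1-en-2-yl]cyclohex-4β-yl]prop-2-enoate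
Conditions: 14 (1.5 equiv), Pd2(dba)3 (2.5 mol %), P(t-Bu)3 (6 mol %), AgOAc (1.3 equiv), toluene, 40 °C, dark
Reagents that add atoms: none
Why: Proposed new method: zerovalent palladium inserts into the C–Br bond of 14, AgOAc takes the bromide and leaves an acetate on divalent palladium that pulls the silyl group off the enol ether (the transmetalation of the Saegusa–Ito oxidation), and the bulky monophosphine makes C–C reductive elimination from the C4-bound palladium enolate faster than β-hydride loss, so the 1-carboxyvinyl group is joined to C4 from the β face, anti to the C5 silyloxy group and in the equatorial position that the still epimerisable C4 prefers, the closest known reaction type being the palladium-catalysed α-arylation and α-alkenylation of silyl enol ethers (Kuwajima–Urabe coupling), not yet shown for a 2-bromoacrylate, whose Michael reactivity is the new hazard and is kept down by having neither free enolate nor fluoride in solution.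

**Step 8**
Reactants: 15 ketone
Product: 16 2-(trimethylsilyl)ethyl 2-[3β-hydroxy-1β-methyl-1α-vinyl-5α-(tert-butyldimethylsilyloxy)-6α-[3-(triethylsilyloxy)prop-1-en-2-yl]cyclohex-4β-yl]prop-2-enoate
Conditions: LiAlH(OtBu)3 (2 equiv), THF, −40 → −10 °C; quench at −40 °C with aq. KNaC4H4O6 (potassium sodium tartrate)
Reagents that add atoms: none
Why: Diastereoselective hydride reduction: in the chair with the C6 side chain axial the β face of the C3 carbonyl is blocked by the syn-axial C1 methyl group, so the bulky hydride enters from the α face and gives the axial 3β-alcohol, while ester and acrylate are inert to this reagent and the cold quench prevents lactonisation.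

**Step 9**
Reactants: 17 3-methylfuran-2(5H)-one
Product: 19 (Z)-4-acetoxy-2-methylbut-2-enoic acid, via sodium hydroxy enoate 18 (not isolated)
Conditions: NaOH (1.0 equiv), H2O/THF, 0 °C → rt, evaporate to dryness; NaH (1.05 equiv), DMF, 0 °C; Ac2O (1.05 equiv), −20 °C; cold aq. NaHSO4 to pH 3
Reagents that add atoms: sodium hydroxide, [Na+].[OH-]; acetic anhydride, CC(=O)OC(C)=O
Why: Saponification keeps the Z double bond fixed by the butenolide ring, and the alkoxide of the resulting alkoxide–carboxylate dianion is acetylated selectively by one equivalent of Ac2O, which avoids a mixed anhydride that would relactonise, before acidification frees the acid.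

**Step 10**
Reactants: 16 3β-alcohol; 19 (Z)-4-acetoxy-2-methylbut-2-enoic acid
Product: 20 2-(trimethylsilyl)ethyl 2-[3α-[(Z)-4-acetoxy-2-methylbut-2-enoyloxy]-1β-methyl-1α-vinyl-5α-(tert-butyldimethylsilyloxy)-6α-[3-(triethylsilyloxy)prop-1-en-2-yl]cyclohex-4β-yl]prop-2-enoate
Conditions: 19 (2.5 equiv), PPh3 (2.5 equiv), DIAD (2.5 equiv), toluene, 0 °C → rt
Reagents that add atoms: none
Why: Mitsunobu reaction: the carboxylate displaces the axial alkoxyphosphonium group by SN2 from the α face, so the ester is formed with inversion at C3 (β-OH to the required α-ester) without touching the Z double bond, the only free hydroxyl in 16 being the one at C3.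

**Step 11**
Reactants: 20 fully protected ester
Product: 21 target CNP0261293.8, 2-[3α-[(Z)-4-acetoxy-2-methylbut-2-enoyloxy]-5α-hydroxy-6α-(3-hydroxyprop-1-en-2-yl)-1β-methyl-1α-vinylcyclohex-4β-yl]prop-2-enoic acid (C1 S; C3 S; C4 S; C5 R; C6 S)
Conditions: tris(dimethylamino)sulfonium difluorotrimethylsilicate (TASF, 6 equiv), DMF, 0 °C → rt; pH 5 NaH2PO4 buffer work-up
Reagents that add atoms: none
Why: Fluoride-mediated global desilylation: the 2-(trimethylsilyl)ethyl ester fragments first (ethene and Me3SiF) to the carboxylate, which cannot lactonise, then both silyl ethers are cleaved, the carboxylic esters survive the weakly basic fluoride source and the pH 5 work-up keeps the γ-hydroxy acid from closing to the lactone.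

**Compound list**
1 | (4-methylfuran-2-yl)methanol | Cc1coc(CO)c1 | starting material
2 | (±)-6-hydroxy-5-methyl-2H-pyran-3(6H)-one | CC1=CC(=O)COC1O | intermediate
3 | (2S)-3-methyl-5-oxo-5,6-dihydro-2H-pyran-2-yl acetate | CC(=O)O[C@@H]1OCC(=O)C=C1C | intermediate
4 | sodium 3-oxobut-1-en-1-olate (sodium formylacetone) | CC(=O)C=C[O-].[Na+] | starting material
5 | (E)-4-(tert-butyldimethylsilyloxy)but-3-en-2-one | CC(=O)/C=C/O[Si](C)(C)C(C)(C)C | intermediate
6 | (E)-1,3-bis(tert-butyldimethylsilyloxy)buta-1,3-diene | C=C(O[Si](C)(C)C(C)(C)C)/C=C/O[Si](C)(C)C(C)(C)C | intermediate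
7 | cis-fused (1S)-1-acetoxy-8a-methyl-5,7-bis(tert-butyldimethylsilyloxy)-4a,5,8,8a-tetrahydro-1H-isochromen-4(3H)-one (C1 β-methyl; ring-fusion bonds α; C5 α-OTBS) | CC(=O)O[C@@H]1OCC(=O)[C@H]2[C@@H](O[Si](C)(C)C(C)(C)C)C=C(O[Si](C)(C)C(C)(C)C)C[C@@]12C | intermediate
8 | (1S)-1-acetoxy-8a-methyl-4-methylene-5,7-bis(tert-butyldimethylsilyloxy)-3,4,4a,5,8,8a-hexahydro-1H-isochromene (configuration as 7) | CC(=O)O[C@@H]1OCC(=C)[C@H]2[C@@H](O[Si](C)(C)C(C)(C)C)C=C(O[Si](C)(C)C(C)(C)C)C[C@@]12C | intermediate
9 | 1β-methyl-3,5α-bis(tert-butyldimethylsilyloxy)-6α-(3-hydroxyprop-1-en-2-yl)cyclohex-3-ene-1α-carbaldehyde | O=C[C@]1(C)CC(O[Si](C)(C)C(C)(C)C)=C[C@H](O[Si](C)(C)C(C)(C)C)[C@@H]1C(=C)CO | intermediate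
10 | 2-[1β-methyl-1α-vinyl-3,5α-bis(tert-butyldimethylsilyloxy)cyclohex-3-en-6α-yl]prop-2-en-1-ol | C=C[C@]1(C)CC(O[Si](C)(C)C(C)(C)C)=C[C@H](O[Si](C)(C)C(C)(C)C)[C@@H]1C(=C)CO | intermediate
11 | 1β-methyl-1α-vinyl-3,5α-bis(tert-butyldimethylsilyloxy)-6α-[3-(triethylsilyloxy)prop-1-en-2-yl]cyclohex-3-ene | C=C[C@]1(C)CC(O[Si](C)(C)C(C)(C)C)=C[C@H](O[Si](C)(C)C(C)(C)C)[C@@H]1C(=C)CO[Si](CC)(CC)CC | intermediate
12 | 2,3-dibromopropanoyl chloride | O=C(Cl)C(Br)CBr | starting material
13 | 2-(trimethylsilyl)ethyl 2,3-dibromopropanoate (racemic) | C[Si](C)(C)CCOC(=O)C(Br)CBr | intermediate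
14 | 2-(trimethylsilyl)ethyl 2-bromoprop-2-enoate | C=C(Br)C(=O)OCC[Si](C)(C)C | intermediate
15 | 2-(trimethylsilyl)ethyl 2-[1β-methyl-3-oxo-1α-vinyl-5α-(tert-butyldimethylsilyloxy)-6α-[3-(triethylsilyloxy)prop-1-en-2-yl]cyclohex-4β-yl]prop-2-enoate | C=C[C@]1(C)CC(=O)[C@@H](C(=C)C(=O)OCC[Si](C)(C)C)[C@H](O[Si](C)(C)C(C)(C)C)[C@@H]1C(=C)CO[Si](CC)(CC)CC | intermediate
16 | 3β-hydroxy compound from 15 (C3 OH axial, cis to the C4 side chain) | C=C[C@]1(C)C[C@@H](O)[C@@H](C(=C)C(=O)OCC[Si](C)(C)C)[C@H](O[Si](C)(C)C(C)(C)C)[C@@H]1C(=C)CO[Si](CC)(CC)CC | intermediate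
17 | 3-methylfuran-2(5H)-one | CC1=CCOC1=O | starting material
18 | sodium (Z)-4-hydroxy-2-methylbut-2-enoate | [Na+].[O-]C(=O)/C(C)=C\CO | intermediate
19 | (Z)-4-acetoxy-2-methylbut-2-enoic acid | OC(=O)/C(C)=C\COC(C)=O | intermediate
20 | 3α-[(Z)-4-acetoxy-2-methylbut-2-enoyl] ester, 5α-OTBS, primary OTES, 2-(trimethylsilyl)ethyl acrylate | C=C[C@]1(C)C[C@H](OC(=O)/C(C)=C\COC(C)=O)[C@@H](C(=C)C(=O)OCC[Si](C)(C)C)[C@H](O[Si](C)(C)C(C)(C)C)[C@@H]1C(=C)CO[Si](CC)(CC)CC | intermediate
21 | CNP0261293.8 | C=C[C@]1(C)C[C@H](OC(=O)/C(C)=C\COC(C)=O)[C@@H](C(=C)C(=O)O)[C@H](O)[C@@H]1C(=C)CO | target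

**Step count and weak points**
Total step count: 11. Longest linear sequence: 8 steps (steps 1, 2, 4, 5, 7, 8, 10, 11).

Steps most likely to fail:

Step 7 (the proposed palladium coupling; risks are conjugate addition to the bromoacrylate, β-hydride loss from the palladium enolate, and loss of the C5 silyloxy group from the product). The fallback uses known chemistry, sets out from 11 and comes back at 15. Mukaiyama aldol addition of 11 to 2-(trimethylsilyl)ethyl 3-bromo-2-oxopropanoate F1 (made from bromopyruvic acid and 2-(trimethylsilyl)ethanol) with BF3·OEt2 in CH2Cl2 at −78 °C gives the β-face bromohydrin 2-(trimethylsilyl)ethyl 3-bromo-2-hydroxy-2-(ring C4β-yl)propanoate F2. Zinc dust in AcOH/THF then removes Br and OH as a reductive 1,2-elimination, which can only give the 1,1-disubstituted double bond of 15.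

Step 4 (thermal cycloaddition onto a β-methyl enone may be too slow below the temperature at which the acetoxypyranone decomposes).

Step 10 (Mitsunobu reaction on a hindered axial alcohol may give elimination towards C4, or retention). The fallback sets out from 16 and 19 and comes back at 20. ClCH2SO2Cl and pyridine at 0 °C convert 16 into the 3β-chloromethanesulfonate of 16 F3. This is displaced with inversion by caesium (Z)-4-acetoxy-2-methylbut-2-enoate F4 (from 19 and Cs2CO3) with 18-crown-6 in toluene at 50 °C.

**Further compounds**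
F1 | step 7 | 2-(trimethylsilyl)ethyl 3-bromo-2-oxopropanoate | O=C(CBr)C(=O)OCC[Si](C)(C)C
F2 | step 7 | bromohydrin: 2-(trimethylsilyl)ethyl 3-bromo-2-hydroxy-2-[1β-methyl-3-oxo-1α-vinyl-5α-(tert-butyldimethylsilyloxy)-6α-[3-(triethylsilyloxy)prop-1-en-2-yl]cyclohex-4β-yl]propanoate (carbinol centre as mixture) | C=C[C@]1(C)CC(=O)[C@@H](C(O)(CBr)C(=O)OCC[Si](C)(C)C)[C@H](O[Si](C)(C)C(C)(C)C)[C@@H]1C(=C)CO[Si](CC)(CC)CC
F3 | step 10 | 3β-chloromethanesulfonate of 16 | C=C[C@]1(C)C[C@@H](OS(=O)(=O)CCl)[C@@H](C(=C)C(=O)OCC[Si](C)(C)C)[C@H](O[Si](C)(C)C(C)(C)C)[C@@H]1C(=C)CO[Si](CC)(CC)CC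
F4 | step 10 | caesium (Z)-4-acetoxy-2-methylbut-2-enoate | [Cs+].[O-]C(=O)/C(C)=C\COC(C)=O
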